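Early times give the speed of this exchange, so we begin there. Ash is the flask asked about, followed so far. Cedar ran earlier with half the ligand at the same starting complex.

| setting | ash | cedar | flask |
|---|---|---|---|
| starting complex | 0.24 M | 0.24 M | 0.24 M |
| incoming ligand | 1.2 equiv | 0.60 equiv | 1.20 equiv |
| remark | the very flask that is asked about, followed so far | run made earlier |  |
| time |  |  | 12 h |

| run | time / min | complex with two exchanged / % | starting complex / % |
|---|---|---|---|
| ash | 80.0 | 17.9 | 52.0 |
| ash | 150 | 25.0 | 39.0 |
| ash | 240 | 25.6 | 28.7 |
| ash | 300 | 25.6 | 26.0 |
| ash | 360 | 21.0 | 20.2 |
| ash | 480 | 19.9 | 17.8 |
| cedar | 2.50 | 0.4 | 98.4 |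
| cedar | 8.00 | 1.2 | 95.2 |
| cedar | 15.0 | 1.9 | 92.0 |
| cedar | 20.0 | 1.1 | 89.1 |
| cedar | 30.0 | 0.6 | 84.7 |
| cedar | 40.0 | 0.9 | 82.0 |

(scatter of a reading: 1 percentage point)

- amounts and yields of complex with two exchanged count crystals too
- given per volume of solution although it is solid: crystals
- the volume of additions can be left aside
- on the list of suspects stand: starting complex + incoming ligand -> leaving ligand + complex with one exchanged; complex with one exchanged + incoming ligand <-> leaving ligand + complex with two exchanged; crystals <-> complex with two exchanged

- Thursday's: at 12 h add starting complex, 50.0 % of the amount charged, then wait 6.0 h
- Sunday's: at 12 h add incoming ligand, 100 % of the amount charged, then wait 6.0 h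
- Wednesday's: at 12 h take out 90 % of the leaving ligand then present, then wait 6.0 h
- Saturday's: change nothing and wait 6.0 h more

- complex with two exchanged, in percent of the starting complex first charged, at 12 h
- the remedy with the largest gain of complex with two exchanged, or "none" below 2 percentage points (Thursday's / Sunday's / Wednesday's / Saturday's / none)
- complex with two exchanged present, in percent of the starting complex first charged, after Sunday's
- complex with two exchanged present, in percent of the starting complex first charged, after Wednesday's

In cedar the starting complex is down to 82.0 % at 40.0 min, while free incoming ligand averages 0.506 equiv. Taken as pseudo-first-order at that ligand, this reads as a half-life of 140 min, and the half-life goes inversely with free ligand. So ash starts at 58.9 min.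

Two things slow the first step in ash. Each starting complex reacted takes one ligand, and each complex with two exchanged takes one more. Free ligand at 480 min is therefore 0.179 equiv, a slowing by 6.70. The starting complex, at 17.8 %, slows the rate by 5.62. Together that is a factor of 37.7.

Free ligand equals the spare ligand, 0.200 equiv, when the two complexes read level, as they nearly do there. At the spare ligand the half-life reckons to 5.89 h. This tail half-life, the half-life of the starting complex once free ligand stands at the charge minus one equivalent, is 6.00 times the opening one.

So the last 240 min before 12 h are shorter than one tail half-life, and we expect 11.1 % of the starting complex still present, still taking ligand. Sunday's raises the spare ligand to 1.40 equiv, which scales the tail half-life to 50.4 min. That figure is a shortest value. Free ligand is the spare ligand plus the starting complex less the complex with two exchanged, so while the second exceeds the first, free ligand stands below the spare ligand and the half-life is longer.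

The forecast said “step one is second order and is starving for ligand late in ash”. It gave 17 % now (range 14.5 % to 19.5 %), Sunday's as best, 63 % after it (range 48 % to 70 %), and 26.5 % after Wednesday's (range 22 % to 31 %).

The flask gives 15.6 % now and Sunday's as best, with a gain of 55 percentage points. After it stand 70.4 %, above the forecast's range, and after Wednesday's 25.3 %.

    starting complex + incoming ligand → leaving ligand + complex with one exchanged (k = 0.0440 M⁻¹ min⁻¹)
    complex with one exchanged + incoming ligand ⇌ leaving ligand + complex with two exchanged (K = 0.350, k = 0.0790 M⁻¹ min⁻¹)
    crystals ⇌ complex with two exchanged, rate k3*(cs3 - [complex with two exchanged]) while solid is left; crystals form when [complex with two exchanged] > cs3 (solubility = 10.0 mM, k = 1.00 min⁻¹)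

At 12 h in ash, the starting complex has a half-life of 6.9 h by the first step, against our tail half-life of 5.89 h, while incoming ligand has 50 min by the forward second step, which is far shorter. The first step then uses ligand at 0.087 of that forward rate, against 1.0 at 64.2 min.

With 2.00 equiv of ligand, the spare ligand is 1.00 equiv and the tail half-life 70.6 min, for free ligand at that level. But in that flask at 12 h the two complexes are not level, and free ligand stands at 0.440 equiv, below the spare ligand. Scaled to that ligand, the half-life is 161 min, so 12 h holds 4.47 of that late length, and free ligand stood higher before. That flask stands at 0.93 % starting complex and 56.9 % complex with two exchanged.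

The earlier runs and the new flask stem from a simulated flask with made-up constants, and the scatter is random.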